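**Plan**

- Ring C is numbered so that C1 carries the 3‑aryl‑3‑oxopropyl chain, C3 the diaryl ether oxygen and C4 the free OH. The retrosynthesis removes four benzyl groups, de‑aromatises ring C to a 2‑aryloxy‑4‑alkylcyclohex‑2‑enone, and cuts that ring at C1–C6 and C2–C3.
- The cut gives an aryloxymethyl vinyl ketone that already holds the ring B phenol oxygen, and a 5‑aryl‑5‑oxopentanal. What allows this is the pattern on ring C: OH on C4, ether oxygen on the neighbouring C3 and the chain on C1 para to the OH, which is the pattern of such a cyclohexenone after aromatisation.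
- Forward: 2,4‑dihydroxyacetophenone is benzylated to supply ring A of both halves. One portion is condensed with vanillin, reduced to the ring B dihydrochalcone, and its phenol is converted to the vinyl ketone via 2‑vinyloxirane. A second portion is chain‑extended through its dimethylhydrazone to the ketoaldehyde.
- Ring C is the only ring made: enamine Michael addition and aldol condensation close it as a cyclohexenone, aerobic dehydrogenation aromatises it, and hydrogenolysis frees the four phenols.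
- Stereochemistry: the target is achiral. Assumption: racemic 2‑vinyloxirane is used, and the carbinol centre and the annulation centre arise as racemates that are erased by oxidation and aromatisation.

Key step: step 9

**Route**

Step 1
Reactants: 1 2,4‑dihydroxyacetophenone
Product: 2 1‑[2,4‑bis(benzyloxy)phenyl]ethan‑1‑one
Conditions: BnBr (2.4 equiv), K2CO3, KI (cat.), DMF, 80 °C
Reagents that add atoms: benzyl bromide, BrCc1ccccc1
Why: Williamson ether synthesis in which both phenoxides, including the hydrogen‑bonded 2‑OH once heated in DMF, are benzylated by SN2 on the benzylic bromide, with no stereocentre formed.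

Step 2
Reactants: 2 1‑[2,4‑bis(benzyloxy)phenyl]ethan‑1‑one; 3 vanillin (4‑hydroxy‑3‑methoxybenzaldehyde)
Product: 4 (E)‑1‑[2,4‑bis(benzyloxy)phenyl]‑3‑(4‑hydroxy‑3‑methoxyphenyl)prop‑2‑en‑1‑one
Conditions: KOH (excess), EtOH–THF–H2O, rt to 40 °C; acidic work‑up
Reagents that add atoms: none
Why: Claisen–Schmidt condensation in which the methyl ketone enolate adds to the non‑enolisable aldehyde and E1cB dehydration gives the conjugated E‑enone, the excess of KOH compensating for the lower electrophilicity of vanillin as its phenoxide.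

Step 3
Reactants: 4 the E‑chalcone
Product: 5 1‑[2,4‑bis(benzyloxy)phenyl]‑3‑(4‑hydroxy‑3‑methoxyphenyl)propan‑1‑one
Conditions: H2 (1 atm), 10% Pd/C, Ph2S (cat.), EtOAc, rt
Reagents that add atoms: none
Why: Chemoselective catalytic hydrogenation, since Pd/C poisoned with diphenyl sulfide should saturate the enone C=C while leaving the aryl benzyl ethers and the aryl ketone untouched.

Step 4
Reactants: 5 the ring B phenol; 6 2‑vinyloxirane (butadiene monoxide, racemic, excess)
Product: 7 1‑[2,4‑bis(benzyloxy)phenyl]‑3‑{4‑[(2‑hydroxybut‑3‑en‑1‑yl)oxy]‑3‑methoxyphenyl}propan‑1‑one (racemic)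
Conditions: K2CO3 (0.3 equiv), DMF, 70 °C, sealed vessel
Reagents that add atoms: none
Why: Base‑catalysed epoxide ring opening in which the phenoxide attacks the unsubstituted terminal carbon of the vinyl oxirane by SN2, the usual regiochemistry under basic non‑ionising conditions, giving the secondary allylic alcohol as a racemate whose stereocentre is removed in step 5.

Step 5
Reactants: 7 the allylic alcohol
Product: 8 1‑[4‑[3‑[2,4‑bis(benzyloxy)phenyl]‑3‑oxopropyl]‑2‑methoxyphenoxy]but‑3‑en‑2‑one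
Conditions: Dess–Martin periodinane, CH2Cl2, 0 °C to rt; used at once
Reagents that add atoms: none
Why: Dess–Martin oxidation of the secondary allylic alcohol under neutral, non‑nucleophilic conditions should deliver the polymerisation‑prone vinyl ketone without touching the benzyl ethers or the aryl ketone.

Step 6
Reactants: 2 1‑[2,4‑bis(benzyloxy)phenyl]ethan‑1‑one
Product: 9 (E)‑1‑[2,4‑bis(benzyloxy)phenyl]ethan‑1‑one N,N‑dimethylhydrazone
Conditions: Me2NNH2 (excess), AcOH (cat.), EtOH, reflux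
Reagents that add atoms: 1,1‑dimethylhydrazine, CN(C)N
Why: Acid‑catalysed hydrazone formation driven by excess reagent, which blocks ketone self‑condensation and prepares a strongly nucleophilic aza‑enolate, the dimethylamino group settling anti to the aryl ring.

Step 7
Reactants: 9 the dimethylhydrazone; 10 2‑(2‑bromoethyl)‑1,3‑dioxolane
Product: 11 1‑[2,4‑bis(benzyloxy)phenyl]‑4‑(1,3‑dioxolan‑2‑yl)butan‑1‑one N,N‑dimethylhydrazone (C=N geometry not defined, lost in step 8)
Conditions: LiN(iPr)2 (LDA), THF, −78 to 0 °C; then 10, 0 °C to rt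
Reagents that add atoms: none
Why: Hydrazone aza‑enolate alkylation, in which lithiation can occur only at the methyl group and the aza‑enolate is alkylated once by the primary bromide in an SN2 reaction, where the corresponding ketone enolate would react sluggishly.

Step 8
Reactants: 11 the alkylated hydrazone acetal
Product: 12 5‑[2,4‑bis(benzyloxy)phenyl]‑5‑oxopentanal
Conditions: 2 M aq HCl, THF, rt
Reagents that add atoms: water, O
Why: Acid hydrolysis cleaves the hydrazone and the dioxolane acetal in one operation, and the 1,5‑ketoaldehyde is safe from intramolecular aldol reaction because only four‑membered rings could form.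

Step 9
Reactants: 8 the aryloxymethyl vinyl ketone; 12 5‑[2,4‑bis(benzyloxy)phenyl]‑5‑oxopentanal
Product: 15 racemic 2‑{4‑[3‑(2,4‑bis(benzyloxy)phenyl)‑3‑oxopropyl]‑2‑methoxyphenoxy}‑4‑{3‑[2,4‑bis(benzyloxy)phenyl]‑3‑oxopropyl}cyclohex‑2‑en‑1‑one, via pyrrolidine enamine 13 (not isolated), via Michael adduct ketoaldehyde 14 (not isolated)
Conditions: 12, pyrrolidine (1.5 equiv), 4 Å MS, toluene, rt, then concentrate; 8, MeCN, 0 °C to rt; AcOH, NaOAc, H2O, 80 °C
Reagents that add atoms: none
Why: Pyrrolidine condenses only with the aldehyde of 12 (the aryl ketone is conjugated and flanked by an ortho benzyloxy group), and the β‑carbon of enamine 13 adds to the terminal CH2 of vinyl ketone 8 in a Stork enamine Michael addition, which makes the C1–C6 bond of ring C and, after buffered hydrolysis, gives ketoaldehyde 14. Pyrrolidinium acetate then promotes the intramolecular aldol condensation in which the aryloxy‑bearing methylene attacks the aldehyde and water is lost, which makes the C2–C3 bond; the closest known reaction type is the amine‑mediated Robinson‑type annulation of aldehydes with vinyl ketones to 4‑substituted cyclohex‑2‑enones, which is also known for alkoxymethyl vinyl ketones. Ring C closes as a six‑membered ring in a 6‑(enolendo)‑exo‑trig aldol step. The one new stereocentre, the carbon bearing the oxopropyl chain, is formed without control as a racemate, which is harmless because step 10 makes it planar. The step needs the ether oxygen to end up next to the ring carbonyl and the chain at the γ‑carbon, and the connectivity secures this: the aldehyde, by far the most electrophilic acceptor (more so as its iminium ion), can be reached through a six‑membered ring only by the aryloxy‑bearing methylene, while the conceivable ketone‑to‑ketone aldols across the 1,7‑diketone are reversible and slower. Chemoselectivity is secured by forming the enamine first and stripping free pyrrolidine before 8 is added, so that N‑addition to the vinyl ketone and its polymerisation are held back.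

Step 10
Reactants: 15 the 2‑aryloxycyclohexenone
Product: 16 1‑[2,4‑bis(benzyloxy)phenyl]‑3‑[4‑(5‑{3‑[2,4‑bis(benzyloxy)phenyl]‑3‑oxopropyl}‑2‑hydroxyphenoxy)‑3‑methoxyphenyl]propan‑1‑one (tetra‑O‑benzyl verbenachalcone)
Conditions: Pd(OCOCF3)2 (10 mol%), 2‑(dimethylamino)pyridine (20 mol%), TsOH (cat.), O2 (1 atm), DMSO, 80 °C
Reagents that add atoms: none
Why: Palladium‑catalysed aerobic dehydrogenation of a cyclohexenone to a phenol, in which a divalent palladium enolate at C6 of the enone undergoes β‑hydride elimination, the cyclohexadienone tautomerises to the arene and so erases the stereocentre, O2 reoxidises zerovalent palladium, and any chalcone formed by over‑dehydrogenation of the side chains is re‑saturated in step 11.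

Step 11
Reactants: 16 tetra‑O‑benzyl verbenachalcone
Product: 17 verbenachalcone, 1‑(2,4‑dihydroxyphenyl)‑3‑[4‑(5‑[3‑(2,4‑dihydroxyphenyl)‑3‑oxopropyl]‑2‑hydroxyphenoxy)‑3‑methoxyphenyl]propan‑1‑one
Conditions: H2 (1 atm), 10% Pd/C, EtOAc–MeOH, rt
Reagents that add atoms: none
Why: Hydrogenolysis of the four aryl benzyl ethers over Pd/C, under which the hydrogen‑bonded 2‑hydroxyaryl ketones, the diaryl ether and the methyl ether should be stable at 1 atm H2 and room temperature.

**Compound list**

1 | 2,4‑dihydroxyacetophenone | CC(=O)c1ccc(O)cc1O | starting material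
2 | 1‑[2,4‑bis(benzyloxy)phenyl]ethan‑1‑one | CC(=O)c1ccc(OCc2ccccc2)cc1OCc1ccccc1 | intermediate
3 | vanillin | COc1cc(C=O)ccc1O | starting material
4 | (E)‑1‑[2,4‑bis(benzyloxy)phenyl]‑3‑(4‑hydroxy‑3‑methoxyphenyl)prop‑2‑en‑1‑one | COc1cc(/C=C/C(=O)c2ccc(OCc3ccccc3)cc2OCc2ccccc2)ccc1O | intermediate
5 | 1‑[2,4‑bis(benzyloxy)phenyl]‑3‑(4‑hydroxy‑3‑methoxyphenyl)propan‑1‑one | COc1cc(CCC(=O)c2ccc(OCc3ccccc3)cc2OCc2ccccc2)ccc1O | intermediate
6 | 2‑vinyloxirane (butadiene monoxide), racemic | C=CC1CO1 | starting material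
7 | 1‑[2,4‑bis(benzyloxy)phenyl]‑3‑{4‑[(2‑hydroxybut‑3‑en‑1‑yl)oxy]‑3‑methoxyphenyl}propan‑1‑one, racemic | COc1cc(CCC(=O)c2ccc(OCc3ccccc3)cc2OCc2ccccc2)ccc1OCC(O)C=C | intermediate
8 | 1‑[4‑[3‑[2,4‑bis(benzyloxy)phenyl]‑3‑oxopropyl]‑2‑methoxyphenoxy]but‑3‑en‑2‑one | COc1cc(CCC(=O)c2ccc(OCc3ccccc3)cc2OCc2ccccc2)ccc1OCC(=O)C=C | intermediate
9 | (E)‑1‑[2,4‑bis(benzyloxy)phenyl]ethan‑1‑one N,N‑dimethylhydrazone | C/C(=N\N(C)C)c1ccc(OCc2ccccc2)cc1OCc1ccccc1 | intermediate
10 | 2‑(2‑bromoethyl)‑1,3‑dioxolane | BrCCC1OCCO1 | starting material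
11 | 1‑[2,4‑bis(benzyloxy)phenyl]‑4‑(1,3‑dioxolan‑2‑yl)butan‑1‑one N,N‑dimethylhydrazone (C=N geometry not defined) | CN(C)N=C(CCCC1OCCO1)c1ccc(OCc2ccccc2)cc1OCc1ccccc1 | intermediate
12 | 5‑[2,4‑bis(benzyloxy)phenyl]‑5‑oxopentanal | O=CCCCC(=O)c1ccc(OCc2ccccc2)cc1OCc1ccccc1 | intermediate
13 | (E)‑1‑[2,4‑bis(benzyloxy)phenyl]‑5‑(pyrrolidin‑1‑yl)pent‑4‑en‑1‑one (not isolated) | O=C(CC/C=C/N1CCCC1)c1ccc(OCc2ccccc2)cc1OCc1ccccc1 | intermediate
14 | 2‑{3‑[2,4‑bis(benzyloxy)phenyl]‑3‑oxopropyl}‑6‑{4‑[3‑(2,4‑bis(benzyloxy)phenyl)‑3‑oxopropyl]‑2‑methoxyphenoxy}‑5‑oxohexanal (racemic, one enantiomer drawn; not isolated) | COc1cc(CCC(=O)c2ccc(OCc3ccccc3)cc2OCc2ccccc2)ccc1OCC(=O)CC[C@@H](C=O)CCC(=O)c1ccc(OCc2ccccc2)cc1OCc1ccccc1 | intermediate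
15 | 2‑{4‑[3‑(2,4‑bis(benzyloxy)phenyl)‑3‑oxopropyl]‑2‑methoxyphenoxy}‑4‑{3‑[2,4‑bis(benzyloxy)phenyl]‑3‑oxopropyl}cyclohex‑2‑en‑1‑one (racemic, one enantiomer drawn) | COc1cc(CCC(=O)c2ccc(OCc3ccccc3)cc2OCc2ccccc2)ccc1OC1=C[C@@H](CCC(=O)c2ccc(OCc3ccccc3)cc2OCc2ccccc2)CCC1=O | intermediate
16 | 1‑[2,4‑bis(benzyloxy)phenyl]‑3‑[4‑(5‑{3‑[2,4‑bis(benzyloxy)phenyl]‑3‑oxopropyl}‑2‑hydroxyphenoxy)‑3‑methoxyphenyl]propan‑1‑one | COc1cc(CCC(=O)c2ccc(OCc3ccccc3)cc2OCc2ccccc2)ccc1Oc1cc(CCC(=O)c2ccc(OCc3ccccc3)cc2OCc2ccccc2)ccc1O | intermediate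
17 | verbenachalcone | COc1cc(CCC(=O)c2ccc(O)cc2O)ccc1Oc1cc(CCC(=O)c2ccc(O)cc2O)ccc1O | target

**Step count and risks**

Total step count: 11. Longest linear sequence: 8 steps (steps 1, 2, 3, 4, 5, 9, 10, 11).

Steps most likely to fail:

1. Step 9. The vinyl ketone may polymerise or take up pyrrolidine at nitrogen faster than it is C‑alkylated, a second Michael addition may occur at the aldehyde α‑carbon, or the aldol closure may stall before dehydration. Fallback: set out from aldehyde 12 and make the ether bond after the ring. Enamine 13 is added to commercial methyl vinyl ketone under the conditions of step 9, giving after buffered hydrolysis 2‑{3‑[2,4‑bis(benzyloxy)phenyl]‑3‑oxopropyl}‑5‑oxohexanal F1, which is not isolated and closes by the same Michael–aldol sequence to 4‑{3‑[2,4‑bis(benzyloxy)phenyl]‑3‑oxopropyl}cyclohex‑2‑en‑1‑one F2. Weitz–Scheffer epoxidation (H2O2, NaOH, MeOH, 0 °C) should give 4‑{3‑[2,4‑bis(benzyloxy)phenyl]‑3‑oxopropyl}‑2,3‑epoxycyclohexan‑1‑one F3, with the oxygen expected trans to the side chain. Phenol 5 with Cs2CO3 in DMF at 70 °C should open the epoxide at the carbon next to the carbonyl to give the trans 2‑aryloxy‑3‑hydroxycyclohexanone F4, which is not isolated and loses water by E1cB. This returns to the route at 15.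

2. Step 10. Dehydrogenation may stop short of the arene, the two dihydrochalcone chains may be oxidised competitively, or the aryl enol ether may be hydrolysed by the acid co‑catalyst. Fallback: set out from 15 and activate every ketone before oxidising. TMSOTf and Et3N in CH2Cl2 at 0 °C should give the tris(trimethylsilyl) enol ether of 15 F5 (ring 2‑silyloxy‑1,3‑diene plus two Z side‑chain silyl enol ethers). Saegusa–Ito oxidation with Pd(OAc)2 in MeCN–DMSO under O2 then aromatises the ring and turns both chains into enones, giving the tetra‑O‑benzyl bis‑chalcone phenol F6. Hydrogenation under the conditions of step 11 saturates both enones while removing the benzyl groups, so the fallback rejoins the route at target 17.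

3. Step 2. The condensation may be slow because vanillin reacts as its electron‑rich phenoxide, with retro‑aldol equilibration and Cannizzaro loss of aldehyde during the long exposure to strong base. Fallback: set out from vanillin 3 and mask the phenol first. Vanillin and 2‑vinyloxirane 6 (K2CO3 cat., DMF, 70 °C) should give 4‑[(2‑hydroxybut‑3‑en‑1‑yl)oxy]‑3‑methoxybenzaldehyde F7. Claisen–Schmidt condensation with ketone 2 (KOH, EtOH, rt) then gives (E)‑1‑[2,4‑bis(benzyloxy)phenyl]‑3‑{4‑[(2‑hydroxybut‑3‑en‑1‑yl)oxy]‑3‑methoxyphenyl}prop‑2‑en‑1‑one F8. Conjugate reduction with [(Ph3P)CuH]6 in wet toluene at rt should reduce only the enone, leaving the terminal alkene and benzyl ethers. This returns to the route at 7 and bypasses steps 3 and 4.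

Further compounds
F1 | step 9 | 2‑{3‑[2,4‑bis(benzyloxy)phenyl]‑3‑oxopropyl}‑5‑oxohexanal (racemic, one enantiomer drawn) | CC(=O)CC[C@@H](C=O)CCC(=O)c1ccc(OCc2ccccc2)cc1OCc1ccccc1
F2 | step 9 | 4‑{3‑[2,4‑bis(benzyloxy)phenyl]‑3‑oxopropyl}cyclohex‑2‑en‑1‑one (racemic, one enantiomer drawn) | O=C1C=C[C@@H](CCC(=O)c2ccc(OCc3ccccc3)cc2OCc2ccccc2)CC1
F3 | step 9 | 4‑{3‑[2,4‑bis(benzyloxy)phenyl]‑3‑oxopropyl}‑2,3‑epoxycyclohexan‑1‑one (racemic, epoxide trans to the side chain, one enantiomer drawn) | O=C1CC[C@H](CCC(=O)c2ccc(OCc3ccccc3)cc2OCc2ccccc2)[C@H]2O[C@@H]12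
F4 | step 9 | 2‑{4‑[3‑(2,4‑bis(benzyloxy)phenyl)‑3‑oxopropyl]‑2‑methoxyphenoxy}‑4‑{3‑[2,4‑bis(benzyloxy)phenyl]‑3‑oxopropyl}‑3‑hydroxycyclohexan‑1‑one (racemic, aryloxy trans to hydroxy, one enantiomer drawn) | O=C1CC[C@H](CCC(=O)c2ccc(OCc3ccccc3)cc2OCc2ccccc2)[C@@H](O)[C@@H]1Oc1ccc(CCC(=O)c2ccc(OCc3ccccc3)cc2OCc2ccccc2)cc1OC
F5 | step 10 | tris(trimethylsilyl) enol ether of 15 (racemic, one enantiomer drawn) | COc1cc(C/C=C(\O[Si](C)(C)C)c2ccc(OCc3ccccc3)cc2OCc2ccccc2)ccc1OC1=C[C@@H](C/C=C(\O[Si](C)(C)C)c2ccc(OCc3ccccc3)cc2OCc2ccccc2)CC=C1O[Si](C)(C)C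
F6 | step 10 | (E)‑1‑[2,4‑bis(benzyloxy)phenyl]‑3‑[4‑(5‑{(E)‑3‑[2,4‑bis(benzyloxy)phenyl]‑3‑oxoprop‑1‑en‑1‑yl}‑2‑hydroxyphenoxy)‑3‑methoxyphenyl]prop‑2‑en‑1‑one | COc1cc(/C=C/C(=O)c2ccc(OCc3ccccc3)cc2OCc2ccccc2)ccc1Oc1cc(/C=C/C(=O)c2ccc(OCc3ccccc3)cc2OCc2ccccc2)ccc1O
F7 | step 2 | 4‑[(2‑hydroxybut‑3‑en‑1‑yl)oxy]‑3‑methoxybenzaldehyde (racemic) | COc1cc(C=O)ccc1OCC(O)C=C
F8 | step 2 | (E)‑1‑[2,4‑bis(benzyloxy)phenyl]‑3‑{4‑[(2‑hydroxybut‑3‑en‑1‑yl)oxy]‑3‑methoxyphenyl}prop‑2‑en‑1‑one (racemic) | COc1cc(/C=C/C(=O)c2ccc(OCc3ccccc3)cc2OCc2ccccc2)ccc1OCC(O)C=C
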